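## Retrosynthetic overview

1. Ring atoms are called C1 (ketone carbon), C2 (heptenyl), C3 (hydroxymethyl), C4 (carbinol), C5 and C6 (oxirane carbons, C6 bearing the butenoic acid chain). Target ⇐ acid unmasking of ketone and acid ⇐ syn reduction at C4 ⇐ tartrate-mediated nucleophilic epoxidation of C5=C6 in quinone monoketal 28 ⇐ PhI(OAc)2/MeOH dearomatization of p-methoxyphenol 27.
2. The pentasubstituted arene ⇐ thermal ring expansion of 4-alkenylcyclobutenone 16: 4π ring opening to a dienylketene, then 6π closure that forms the C1–C6 bond and makes the six-membered carbocycle.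
3. 16 ⇐ diisopropyl squarate by three regiodefined organolithium additions (heptenyl, butenyl, methoxymethoxymethyl); the enoate chain is completed by Wittig olefination after the ring expansion.
4. Enabling feature: C1 and C4 both carry oxygen and flank the C2=C3 double bond, and C5–C6 is a two-carbon oxirane unit. The carbocycle is therefore a masked 1,4-benzoquinone whose C1–C4 map onto the four ring carbons of a 4-oxycyclobutenone and whose C5–C6 map onto a vinyl group on that ring.
5. Ring order: cyclobutene (purchased) → six-membered carbocycle (step 6) → oxirane (step 14).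

Key step: step 6

Assumption: the facial sense of the tartrate-mediated epoxidation (step 14) is taken to be set by the diisopropyl tartrate enantiomer; the route is written for the one that gives the epoxide drawn.

## Route

Step 1
Reactants: 1 [(1E)-hept-1-en-1-yl]boronic acid
Product: 2 (1E)-1-iodohept-1-ene
Conditions: N-iodosuccinimide, MeCN, 0 °C → rt, dark
Reagents that add atoms: N-iodosuccinimide `O=C1CCC(=O)N1I`
Why: ipso-iododeboronation of an alkenylboronic acid (halodeboronation) should proceed with retention, so the E geometry of the commercial boronic acid is carried into the iodide.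

Step 2
Reactants: 2 (1E)-1-iodohept-1-ene; 3 3,4-di(propan-2-yloxy)cyclobut-3-ene-1,2-dione (diisopropyl squarate)
Product: 6 3-[(1E)-hept-1-en-1-yl]-4-(propan-2-yloxy)cyclobut-3-ene-1,2-dione, via (1E)-hept-1-en-1-yllithium 4 (not isolated), via lithium alkoxide of the squarate 1,2-adduct 5 (not isolated)
Conditions: t-BuLi (2 equiv), Et2O, −78 °C; 3, THF, −78 °C; then 2 M aq. HCl, 0 °C → rt
Reagents that add atoms: water `O`
Why: iodine–lithium exchange with retention gives the alkenyllithium, which adds 1,2 to one squarate carbonyl; acid then ionizes the tertiary carbinol and hydrolyzes the vinylogous ester (the standard squarate addition–hydrolysis sequence) to the 3-alkenyl-4-alkoxycyclobutenedione.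

Step 3
Reactants: 7 (but-3-yn-1-yloxy)(tert-butyl)dimethylsilane
Product: 9 tert-butyl{[(3E)-4-iodobut-3-en-1-yl]oxy}dimethylsilane, via alkenylzirconocene chloride 8 (not isolated)
Conditions: Cp2Zr(H)Cl, THF, rt; then I2, 0 °C
Reagents that add atoms: iodine `II`
Why: syn hydrozirconation of the terminal alkyne places zirconium on the terminal carbon and iodinolysis of the C–Zr bond occurs with retention, which should give the E iodide only.

Step 4
Reactants: 9 tert-butyl{[(3E)-4-iodobut-3-en-1-yl]oxy}dimethylsilane; 6 3-[(1E)-hept-1-en-1-yl]-4-(propan-2-yloxy)cyclobut-3-ene-1,2-dione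
Product: 12 4-[(1E)-4-{[tert-butyl(dimethyl)silyl]oxy}but-1-en-1-yl]-2-[(1E)-hept-1-en-1-yl]-4-(methoxymethoxy)-3-(propan-2-yloxy)cyclobut-2-en-1-one (racemic), via alkenyllithium 10 (not isolated), via lithium alkoxide of the 1,2-adduct 11 (not isolated)
Conditions: t-BuLi (2 equiv), Et2O, −78 °C; 6, THF, −78 °C; then MOMCl, −78 → 0 °C
Reagents that add atoms: chloromethyl methyl ether `COCCl`
Why: the alkenyllithium adds 1,2 to the carbonyl flanking the isopropoxy-bearing carbon, because the other carbonyl is deactivated as a vinylogous ester, and the tertiary lithium alkoxide is O-alkylated in situ; the new stereocentre forms as a racemate and is erased in step 6.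

Step 5
Reactants: 13 tributyl[(methoxymethoxy)methyl]stannane; 12 4-[(1E)-4-{[tert-butyl(dimethyl)silyl]oxy}but-1-en-1-yl]-2-[(1E)-hept-1-en-1-yl]-4-(methoxymethoxy)-3-(propan-2-yloxy)cyclobut-2-en-1-one
Product: 16 4-[(1E)-4-{[tert-butyl(dimethyl)silyl]oxy}but-1-en-1-yl]-2-[(1E)-hept-1-en-1-yl]-4-(methoxymethoxy)-3-[(methoxymethoxy)methyl]cyclobut-2-en-1-one (racemic), via [(methoxymethoxy)methyl]lithium 14 (not isolated), via lithium alkoxide of the 1,2-adduct 15 (not isolated)
Conditions: n-BuLi, THF, −78 °C; 12, −78 °C; then 0.5 M aq. HCl, THF, 0 °C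
Reagents that add atoms: water `O`
Why: tin–lithium exchange gives the α-alkoxymethyllithium, which adds 1,2 to the vinylogous ester carbonyl; brief mild acid ionizes the carbinol and hydrolyzes the enol ether with 1,3-carbonyl transposition (Stork–Danheiser-type sequence), which puts the protected hydroxymethyl carbon on the alkene carbon next to the quaternary centre and the ketone next to the heptenyl-bearing carbon.

Step 6
Reactants: 16 4-[(1E)-4-{[tert-butyl(dimethyl)silyl]oxy}but-1-en-1-yl]-2-[(1E)-hept-1-en-1-yl]-4-(methoxymethoxy)-3-[(methoxymethoxy)methyl]cyclobut-2-en-1-one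
Product: 19 6-(2-{[tert-butyl(dimethyl)silyl]oxy}ethyl)-2-[(1E)-hept-1-en-1-yl]-4-(methoxymethoxy)-3-[(methoxymethoxy)methyl]phenol, via dienylketene 17 (not isolated), via cyclohexa-2,4-dienone 18 (not isolated)
Conditions: degassed toluene (0.01 M), 110 °C, Ar
Reagents that add atoms: none
Why: Heating opens the cyclobutenone by conrotatory 4π electrocyclic cleavage of the bond between the carbonyl carbon and the quaternary carbon; the methoxymethoxy donor on that carbon rotates outward (torquoselectivity), so the butenyl group turns inward and dienylketene 17 forms with the alkene cis to the ketene. Thermal disrotatory 6π electrocyclization then joins the ketene carbon (later ketone carbon C1) to the terminal alkene carbon (later oxirane carbon C6), closing the six-membered carbocycle, and dienone 18 enolizes irreversibly to phenol 19. The closest known reaction type is the thermal ring expansion of 4-alkenyl-4-oxycyclobutenones to hydroquinone derivatives (Moore rearrangement). No stereocentre survives, since the racemic quaternary carbon of 16 becomes sp2 and the sp3 carbon of 18 is lost on aromatization; the step fixes constitution only, but all of it, because each ring carbon inherits its substituent from a defined cyclobutenone or alkene position. The selectivities needed are inward rotation of the alkenyl group, secured by the oxygen donor on the same carbon, and ring closure faster than capture of the ketene, secured by capping both oxygens (a free hydroxymethyl would close a butenolide) and by dilute, aprotic, degassed conditions.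

Step 7
Reactants: 19 6-(2-{[tert-butyl(dimethyl)silyl]oxy}ethyl)-2-[(1E)-hept-1-en-1-yl]-4-(methoxymethoxy)-3-[(methoxymethoxy)methyl]phenol
Product: 20 tert-butyl(2-{3-[(1E)-hept-1-en-1-yl]-2-methoxy-5-(methoxymethoxy)-4-[(methoxymethoxy)methyl]phenyl}ethoxy)dimethylsilane
Conditions: MeI, K2CO3, DMF, rt
Reagents that add atoms: iodomethane `CI`
Why: Williamson O-methylation of the only free phenol marks the C1 oxygen as the one that will later become the ketal.

Step 8
Reactants: 20 tert-butyl(2-{3-[(1E)-hept-1-en-1-yl]-2-methoxy-5-(methoxymethoxy)-4-[(methoxymethoxy)methyl]phenyl}ethoxy)dimethylsilane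
Product: 21 2-{3-[(1E)-hept-1-en-1-yl]-2-methoxy-5-(methoxymethoxy)-4-[(methoxymethoxy)methyl]phenyl}ethan-1-ol
Conditions: HF·pyridine, pyridine, THF, 0 °C → rt
Reagents that add atoms: none
Why: fluoride cleaves the primary silyl ether, while the two methoxymethyl acetals and the aryl methyl ether are inert to buffered HF·pyridine.

Step 9
Reactants: 21 2-{3-[(1E)-hept-1-en-1-yl]-2-methoxy-5-(methoxymethoxy)-4-[(methoxymethoxy)methyl]phenyl}ethan-1-ol
Product: 22 {3-[(1E)-hept-1-en-1-yl]-2-methoxy-5-(methoxymethoxy)-4-[(methoxymethoxy)methyl]phenyl}acetaldehyde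
Conditions: Dess–Martin periodinane, CH2Cl2, 0 °C → rt; used crude
Reagents that add atoms: none
Why: Dess–Martin oxidation converts the primary alcohol into the arylacetaldehyde under near-neutral conditions that should not enolize it or touch the diene.

Step 10
Reactants: 23 tert-butyl 2-bromopropanoate
Product: 25 tert-butyl 2-(triphenylphosphoranylidene)propanoate, via phosphonium bromide 24 (not isolated)
Conditions: PPh3, toluene, 90 °C; then 2 M aq. NaOH, CH2Cl2, 0 °C
Reagents that add atoms: triphenylphosphine `c1ccc(cc1)P(c1ccccc1)c1ccccc1`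
Why: SN2 quaternization of the phosphine by the α-bromo ester followed by deprotonation of the ester-stabilized phosphonium salt is the standard preparation of such stabilized ylides.

Step 11
Reactants: 22 {3-[(1E)-hept-1-en-1-yl]-2-methoxy-5-(methoxymethoxy)-4-[(methoxymethoxy)methyl]phenyl}acetaldehyde; 25 tert-butyl 2-(triphenylphosphoranylidene)propanoate
Product: 26 tert-butyl (2E)-4-{3-[(1E)-hept-1-en-1-yl]-2-methoxy-5-(methoxymethoxy)-4-[(methoxymethoxy)methyl]phenyl}-2-methylbut-2-enoate
Conditions: CH2Cl2, rt → 40 °C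
Reagents that add atoms: none
Why: Wittig olefination with an α-methyl stabilized ylide should give the E trisubstituted enoate, and the weakly basic ylide should not move the new double bond into conjugation with the arene.

Step 12
Reactants: 26 tert-butyl (2E)-4-{3-[(1E)-hept-1-en-1-yl]-2-methoxy-5-(methoxymethoxy)-4-[(methoxymethoxy)methyl]phenyl}-2-methylbut-2-enoate
Product: 27 tert-butyl (2E)-4-{3-[(1E)-hept-1-en-1-yl]-5-hydroxy-4-(hydroxymethyl)-2-methoxyphenyl}-2-methylbut-2-enoate
Conditions: ZnBr2 (2 equiv), n-PrSH (4 equiv), CH2Cl2, 0 °C, 10 min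
Reagents that add atoms: none
Why: Lewis acid–thiol cleavage of both methoxymethyl acetals (ZnBr2 activation, thiol attack at the acetal carbon) is fast at 0 °C, so the tert-butyl ester, the diene and the electron-rich benzylic C–O bond should survive the short exposure.

Step 13
Reactants: 27 tert-butyl (2E)-4-{3-[(1E)-hept-1-en-1-yl]-5-hydroxy-4-(hydroxymethyl)-2-methoxyphenyl}-2-methylbut-2-enoate
Product: 28 tert-butyl (2E)-4-{5-[(1E)-hept-1-en-1-yl]-4-(hydroxymethyl)-6,6-dimethoxy-3-oxocyclohexa-1,4-dien-1-yl}-2-methylbut-2-enoate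
Conditions: PhI(OAc)2, MeOH, 0 °C
Reagents that add atoms: methanol `CO`
Why: oxidative dearomatization of a p-methoxyphenol with PhI(OAc)2 lets methanol add at the methoxy-bearing para carbon, so the ketal sits on C1 and the free ketone on C4 next to the hydroxymethyl-bearing carbon.

Step 14
Reactants: 28 tert-butyl (2E)-4-{5-[(1E)-hept-1-en-1-yl]-4-(hydroxymethyl)-6,6-dimethoxy-3-oxocyclohexa-1,4-dien-1-yl}-2-methylbut-2-enoate
Product: 29 tert-butyl (2E)-4-[(1R,6S)-3-[(1E)-hept-1-en-1-yl]-4-(hydroxymethyl)-2,2-dimethoxy-5-oxo-7-oxabicyclo[4.1.0]hept-3-en-1-yl]-2-methylbut-2-enoate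
Conditions: Ph3COOH, NaN(SiMe3)2, diisopropyl tartrate (one enantiomer, whichever gives 29), 4 Å molecular sieves, toluene, −78 → −50 °C
Reagents that add atoms: trityl hydroperoxide `OOC(c1ccccc1)(c1ccccc1)c1ccccc1`
Why: tartrate-mediated nucleophilic (Weitz–Scheffer) epoxidation, in which the sodium alkoxide of the hydroxymethyl group and the sodium tartrate deliver the trityl peroxide anion to one face of the C4(=O)–C5=C6 enone arm (the other arm has a fully substituted β-carbon and carries the alkoxide), sets C5 and C6 together as a cis-oxirane whose absolute configuration is reagent-controlled.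

Step 15
Reactants: 29 tert-butyl (2E)-4-[(1R,6S)-3-[(1E)-hept-1-en-1-yl]-4-(hydroxymethyl)-2,2-dimethoxy-5-oxo-7-oxabicyclo[4.1.0]hept-3-en-1-yl]-2-methylbut-2-enoate
Product: 30 tert-butyl (2E)-4-[(1R,5R,6R)-3-[(1E)-hept-1-en-1-yl]-5-hydroxy-4-(hydroxymethyl)-2,2-dimethoxy-7-oxabicyclo[4.1.0]hept-3-en-1-yl]-2-methylbut-2-enoate
Conditions: NaBH4, CeCl3·7H2O, MeOH, −78 °C
Reagents that add atoms: none
Why: Luche 1,2-reduction of the only ketone, with hydride arriving anti to the adjacent oxirane C–O bond (polar Felkin–Anh, less hindered face), should place the new hydroxyl cis to the oxirane oxygen and leave the enoate untouched.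

Step 16
Reactants: 30 tert-butyl (2E)-4-[(1R,5R,6R)-3-[(1E)-hept-1-en-1-yl]-5-hydroxy-4-(hydroxymethyl)-2,2-dimethoxy-7-oxabicyclo[4.1.0]hept-3-en-1-yl]-2-methylbut-2-enoate
Product: 31 (2E)-4-[(1R,5R,6R)-3-[(1E)-hept-1-en-1-yl]-5-hydroxy-4-(hydroxymethyl)-2-oxo-7-oxabicyclo[4.1.0]hept-3-en-1-yl]-2-methylbut-2-enoic acid (CNP0332048.1)
Conditions: CF3CO2H/CH2Cl2/H2O (20:78:2), 0 °C → rt
Reagents that add atoms: water `O`
Why: aqueous trifluoroacetic acid hydrolyzes the dimethyl ketal through an allylically stabilized oxocarbenium ion and cleaves the tert-butyl ester by alkyl–oxygen fission, while the oxirane, flanked by the emerging ketone and the carbinol, is deactivated toward acid opening and no stereocentre is touched.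

## Compound list

1 | [(1E)-hept-1-en-1-yl]boronic acid | `CCCCC/C=C/B(O)O` | starting material
2 | (1E)-1-iodohept-1-ene | `CCCCC/C=C/I` | intermediate
3 | 3,4-di(propan-2-yloxy)cyclobut-3-ene-1,2-dione (diisopropyl squarate) | `CC(C)OC1=C(OC(C)C)C(=O)C1=O` | starting material
4 | (1E)-hept-1-en-1-yllithium | `[Li]/C=C/CCCCC` | intermediate
5 | lithium 1-[(1E)-hept-1-en-1-yl]-4-oxo-2,3-di(propan-2-yloxy)cyclobut-2-en-1-olate (racemic) | `CCCCC/C=C/C1(O[Li])C(OC(C)C)=C(OC(C)C)C1=O` | intermediate
6 | 3-[(1E)-hept-1-en-1-yl]-4-(propan-2-yloxy)cyclobut-3-ene-1,2-dione | `CCCCC/C=C/C1=C(OC(C)C)C(=O)C1=O` | intermediate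
7 | (but-3-yn-1-yloxy)(tert-butyl)dimethylsilane | `C#CCCO[Si](C)(C)C(C)(C)C` | starting material
8 | chlorobis(cyclopentadienyl)[(1E)-4-{[tert-butyl(dimethyl)silyl]oxy}but-1-en-1-yl]zirconium | `CC(C)(C)[Si](C)(C)OCC/C=C/[Zr](Cl)(C1C=CC=C1)C1C=CC=C1` | intermediate
9 | tert-butyl{[(3E)-4-iodobut-3-en-1-yl]oxy}dimethylsilane | `CC(C)(C)[Si](C)(C)OCC/C=C/I` | intermediate
10 | [(1E)-4-{[tert-butyl(dimethyl)silyl]oxy}but-1-en-1-yl]lithium | `[Li]/C=C/CCO[Si](C)(C)C(C)(C)C` | intermediate
11 | lithium 1-[(1E)-4-{[tert-butyl(dimethyl)silyl]oxy}but-1-en-1-yl]-3-[(1E)-hept-1-en-1-yl]-4-oxo-2-(propan-2-yloxy)cyclobut-2-en-1-olate (racemic) | `CCCCC/C=C/C1=C(OC(C)C)C(O[Li])(/C=C/CCO[Si](C)(C)C(C)(C)C)C1=O` | intermediate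
12 | 4-[(1E)-4-{[tert-butyl(dimethyl)silyl]oxy}but-1-en-1-yl]-2-[(1E)-hept-1-en-1-yl]-4-(methoxymethoxy)-3-(propan-2-yloxy)cyclobut-2-en-1-one (racemic) | `CCCCC/C=C/C1=C(OC(C)C)C(OCOC)(/C=C/CCO[Si](C)(C)C(C)(C)C)C1=O` | intermediate
13 | tributyl[(methoxymethoxy)methyl]stannane | `CCCC[Sn](CCCC)(CCCC)COCOC` | starting material
14 | [(methoxymethoxy)methyl]lithium | `[Li]COCOC` | intermediate
15 | lithium 4-[(1E)-4-{[tert-butyl(dimethyl)silyl]oxy}but-1-en-1-yl]-2-[(1E)-hept-1-en-1-yl]-4-(methoxymethoxy)-1-[(methoxymethoxy)methyl]-3-(propan-2-yloxy)cyclobut-2-en-1-olate (mixture of diastereomers) | `CCCCC/C=C/C1=C(OC(C)C)C(OCOC)(/C=C/CCO[Si](C)(C)C(C)(C)C)C1(O[Li])COCOC` | intermediate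
16 | 4-[(1E)-4-{[tert-butyl(dimethyl)silyl]oxy}but-1-en-1-yl]-2-[(1E)-hept-1-en-1-yl]-4-(methoxymethoxy)-3-[(methoxymethoxy)methyl]cyclobut-2-en-1-one (racemic) | `CCCCC/C=C/C1=C(COCOC)C(OCOC)(/C=C/CCO[Si](C)(C)C(C)(C)C)C1=O` | intermediate
17 | (3Z,5E)-8-{[tert-butyl(dimethyl)silyl]oxy}-2-[(1E)-hept-1-en-1-yl]-4-(methoxymethoxy)-3-[(methoxymethoxy)methyl]octa-1,3,5-trien-1-one (dienylketene) | `CCCCC/C=C/C(=C=O)C(\COCOC)=C(OCOC)/C=C/CCO[Si](C)(C)C(C)(C)C` | intermediate
18 | 6-(2-{[tert-butyl(dimethyl)silyl]oxy}ethyl)-2-[(1E)-hept-1-en-1-yl]-4-(methoxymethoxy)-3-[(methoxymethoxy)methyl]cyclohexa-2,4-dien-1-one (racemic) | `CCCCC/C=C/C1=C(COCOC)C(OCOC)=CC(CCO[Si](C)(C)C(C)(C)C)C1=O` | intermediate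
19 | 6-(2-{[tert-butyl(dimethyl)silyl]oxy}ethyl)-2-[(1E)-hept-1-en-1-yl]-4-(methoxymethoxy)-3-[(methoxymethoxy)methyl]phenol | `CCCCC/C=C/c1c(O)c(CCO[Si](C)(C)C(C)(C)C)cc(OCOC)c1COCOC` | intermediate
20 | tert-butyl(2-{3-[(1E)-hept-1-en-1-yl]-2-methoxy-5-(methoxymethoxy)-4-[(methoxymethoxy)methyl]phenyl}ethoxy)dimethylsilane | `CCCCC/C=C/c1c(OC)c(CCO[Si](C)(C)C(C)(C)C)cc(OCOC)c1COCOC` | intermediate
21 | 2-{3-[(1E)-hept-1-en-1-yl]-2-methoxy-5-(methoxymethoxy)-4-[(methoxymethoxy)methyl]phenyl}ethan-1-ol | `CCCCC/C=C/c1c(OC)c(CCO)cc(OCOC)c1COCOC` | intermediate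
22 | {3-[(1E)-hept-1-en-1-yl]-2-methoxy-5-(methoxymethoxy)-4-[(methoxymethoxy)methyl]phenyl}acetaldehyde | `CCCCC/C=C/c1c(OC)c(CC=O)cc(OCOC)c1COCOC` | intermediate
23 | tert-butyl 2-bromopropanoate (racemic) | `CC(Br)C(=O)OC(C)(C)C` | starting material
24 | (1-tert-butoxy-1-oxopropan-2-yl)triphenylphosphonium bromide | `CC(C(=O)OC(C)(C)C)[P+](c1ccccc1)(c1ccccc1)c1ccccc1.[Br-]` | intermediate
25 | tert-butyl 2-(triphenylphosphoranylidene)propanoate | `CC(C(=O)OC(C)(C)C)=P(c1ccccc1)(c1ccccc1)c1ccccc1` | intermediate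
26 | tert-butyl (2E)-4-{3-[(1E)-hept-1-en-1-yl]-2-methoxy-5-(methoxymethoxy)-4-[(methoxymethoxy)methyl]phenyl}-2-methylbut-2-enoate | `CCCCC/C=C/c1c(OC)c(C/C=C(\C)C(=O)OC(C)(C)C)cc(OCOC)c1COCOC` | intermediate
27 | tert-butyl (2E)-4-{3-[(1E)-hept-1-en-1-yl]-5-hydroxy-4-(hydroxymethyl)-2-methoxyphenyl}-2-methylbut-2-enoate | `CCCCC/C=C/c1c(OC)c(C/C=C(\C)C(=O)OC(C)(C)C)cc(O)c1CO` | intermediate
28 | tert-butyl (2E)-4-{5-[(1E)-hept-1-en-1-yl]-4-(hydroxymethyl)-6,6-dimethoxy-3-oxocyclohexa-1,4-dien-1-yl}-2-methylbut-2-enoate | `CCCCC/C=C/C1=C(CO)C(=O)C=C(C/C=C(\C)C(=O)OC(C)(C)C)C1(OC)OC` | intermediate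
29 | tert-butyl (2E)-4-[(1R,6S)-3-[(1E)-hept-1-en-1-yl]-4-(hydroxymethyl)-2,2-dimethoxy-5-oxo-7-oxabicyclo[4.1.0]hept-3-en-1-yl]-2-methylbut-2-enoate | `CCCCC/C=C/C1=C(CO)C(=O)[C@H]2O[C@@]2(C/C=C(\C)C(=O)OC(C)(C)C)C1(OC)OC` | intermediate
30 | tert-butyl (2E)-4-[(1R,5R,6R)-3-[(1E)-hept-1-en-1-yl]-5-hydroxy-4-(hydroxymethyl)-2,2-dimethoxy-7-oxabicyclo[4.1.0]hept-3-en-1-yl]-2-methylbut-2-enoate | `CCCCC/C=C/C1=C(CO)[C@@H](O)[C@H]2O[C@@]2(C/C=C(\C)C(=O)OC(C)(C)C)C1(OC)OC` | intermediate
31 | (2E)-4-[(1R,5R,6R)-3-[(1E)-hept-1-en-1-yl]-5-hydroxy-4-(hydroxymethyl)-2-oxo-7-oxabicyclo[4.1.0]hept-3-en-1-yl]-2-methylbut-2-enoic acid | `CCCCC/C=C/C1=C(CO)[C@@H](O)[C@H]2O[C@@]2(C/C=C(\C)C(=O)O)C1=O` | target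

## Step count and risks

Total step count: 16. Longest linear sequence: 14 steps (steps 1, 2, 4–9, 11–16); steps 3 and 10 are side branches.

**Step 14 (epoxidation).** What may go wrong: insufficient enantiofacial discrimination by the tartrate–sodium alkoxide assembly, since a heptenyl group stands where the best-matched substrates carry a halogen, or partial attack of the peroxide on the other enone arm. The fallback replaces reagent control by a covalently bound auxiliary, which turns the problem into one of separable diastereomers. It sets out from 28: transketalization with anti-pentane-2,4-diol (one antipode, chosen to favour the needed oxirane configuration; BF3·OEt2 cat., CH2Cl2, −20 °C) should give the spiro 1,3-dioxane ketal analogue of 28 F1. Weitz–Scheffer epoxidation (t-BuOOH, DBU, CH2Cl2, 0 °C), biased by the ketal methyl groups, should give the spiro ketal analogue of 29 F2, with the minor diastereomer removed by chromatography. Luche reduction as in step 15 gives the spiro ketal analogue of 30 F3, and the conditions of step 16, run longer, hydrolyze the cyclic ketal and the ester. The fallback comes back to the route at 31.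

**Step 12 (unmasking of the two hydroxyls).** What may go wrong: ionization of the electron-rich benzylic C–O bond once the neighbouring phenol is free (quinone-methide-type loss of the benzylic oxygen and capture by the thiol), or partial loss of the tert-butyl ester. The fallback stages the unmasking around the dearomatization, so that no free ortho-hydroxybenzyl ether meets a Lewis acid on the arene. It sets out from 26: NaHSO4 on silica gel (CH2Cl2, rt) removes only the phenolic acetal and gives tert-butyl (2E)-4-{3-[(1E)-hept-1-en-1-yl]-5-hydroxy-2-methoxy-4-[(methoxymethoxy)methyl]phenyl}-2-methylbut-2-enoate F4. PhI(OAc)2 in MeOH then gives the methoxymethyl-protected quinone monoketal F5. Me3SiOTf with 2,2′-bipyridyl (CH2Cl2, 0 °C; then H2O) cleaves the remaining formaldehyde acetal through a pyridinium intermediate, without a free carbocation and without touching the ketone dimethyl ketal. The fallback comes back to the route at 28.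

**Step 16 (final acid step).** What may go wrong: acid-mediated opening of the oxirane or ionization of the doubly allylic secondary alcohol during the comparatively slow tert-butyl ester cleavage. The fallback separates the two deprotections and removes the ester by silyl transfer instead of Brønsted acid. It sets out from 30: pyridinium p-toluenesulfonate in acetone/H2O (rt) hydrolyzes only the ketal and gives the tert-butyl ester of the target F6. Me3SiOTf with 2,6-lutidine (CH2Cl2, 0 °C) converts the tert-butyl ester into the trimethylsilyl ester and silylates both hydroxyls, giving the tris(trimethylsilyl) derivative F7, which is desilylated on work-up with aqueous citric acid in MeOH. The fallback comes back to the route at 31.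

Further compounds
F1 | step 14 | tert-butyl (2E)-4-[trans-11-[(1E)-hept-1-en-1-yl]-10-(hydroxymethyl)-2,4-dimethyl-9-oxo-1,5-dioxaspiro[5.5]undeca-7,10-dien-7-yl]-2-methylbut-2-enoate (spiro pentanediol ketal analogue of 28; pentanediol stereocentres left unspecified in the SMILES of F1–F3) | `CCCCC/C=C/C1=C(CO)C(=O)C=C(C/C=C(\C)C(=O)OC(C)(C)C)C12OC(C)CC(C)O2`
F2 | step 14 | anti-pentane-2,4-diyl spiro ketal analogue of 29 (same oxirane configuration as 29, 1,3-dioxane in place of the two methoxy groups) | `CCCCC/C=C/C1=C(CO)C(=O)[C@H]2O[C@@]2(C/C=C(\C)C(=O)OC(C)(C)C)C13OC(C)CC(C)O3`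
F3 | step 14 | anti-pentane-2,4-diyl spiro ketal analogue of 30 (same three ring stereocentres as 30) | `CCCCC/C=C/C1=C(CO)[C@@H](O)[C@H]2O[C@@]2(C/C=C(\C)C(=O)OC(C)(C)C)C13OC(C)CC(C)O3`
F4 | step 12 | tert-butyl (2E)-4-{3-[(1E)-hept-1-en-1-yl]-5-hydroxy-2-methoxy-4-[(methoxymethoxy)methyl]phenyl}-2-methylbut-2-enoate | `CCCCC/C=C/c1c(OC)c(C/C=C(\C)C(=O)OC(C)(C)C)cc(O)c1COCOC`
F5 | step 12 | tert-butyl (2E)-4-{5-[(1E)-hept-1-en-1-yl]-6,6-dimethoxy-4-[(methoxymethoxy)methyl]-3-oxocyclohexa-1,4-dien-1-yl}-2-methylbut-2-enoate | `CCCCC/C=C/C1=C(COCOC)C(=O)C=C(C/C=C(\C)C(=O)OC(C)(C)C)C1(OC)OC`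
F6 | step 16 | tert-butyl (2E)-4-[(1R,5R,6R)-3-[(1E)-hept-1-en-1-yl]-5-hydroxy-4-(hydroxymethyl)-2-oxo-7-oxabicyclo[4.1.0]hept-3-en-1-yl]-2-methylbut-2-enoate | `CCCCC/C=C/C1=C(CO)[C@@H](O)[C@H]2O[C@@]2(C/C=C(\C)C(=O)OC(C)(C)C)C1=O`
F7 | step 16 | trimethylsilyl (2E)-4-[(1R,5R,6R)-3-[(1E)-hept-1-en-1-yl]-2-oxo-5-[(trimethylsilyl)oxy]-4-{[(trimethylsilyl)oxy]methyl}-7-oxabicyclo[4.1.0]hept-3-en-1-yl]-2-methylbut-2-enoate | `CCCCC/C=C/C1=C(CO[Si](C)(C)C)[C@@H](O[Si](C)(C)C)[C@H]2O[C@@]2(C/C=C(\C)C(=O)O[Si](C)(C)C)C1=O`
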